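**Retrosynthetic overview**

1. The plan rests on the acyclic C12–C15 segment of the acyl chain: the hydroxyls on C13 and C14 are erythro to each other and to the C15 hydroxyl and sit beside the C12 methyl centre, which is the pattern left by syn addition of two oxygens to one face of a (Z)-C13=C14 alkene; none of these atoms lies in a ring.
2. Last disconnection: C8=C9 (Horner–Wadsworth–Emmons) between a C9–C23 (Z)-3-chloroenal and a C1–C8 trienyl phosphonate that already carries the protected cyclohexyl ester; the C10=C11(Cl) unit comes from a C11 aldehyde via alkyne, ynoate and trans-hydrochlorination.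
3. Key disconnection: C13–O and C14–O by OsO4 on the Z alkene, made by a Z-selective Wittig reaction between a Roche-ester ylide (C11–C13) and the C14 aldehyde of a bought syn-1,3-dioxane that holds C15 and C17.
4. C18 and C19 come from enamine-catalysed α-chlorination of the C19 aldehyde and anti addition of lithium butynide; the C20 alkyne stands in for the E alkene until the osmylation is over.
5. No ring of the target is formed on the way: the cyclohexane ring C1′–C6′ is bought as (S)-cyclohex-3-enecarboxylic acid (cis-diol set by iodolactone, epoxide and acetoxonium inversion before coupling), and the only rings closed are protective (15,17-acetonide bought, 13,14-acetonide closed after the key step).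

Key step: step 11

**Remarks**

- Numbering: chain carbons are numbered as in the acyl chain of 54 (C1 ester carbonyl, C6 and C12 bear CH3, C11 and C18 bear Cl, C23 terminal CH3); ring carbons are C1′–C6′ (C1′ bears the carboxyl, C3′ the acyloxy group, C4′ the hydroxyl).
- Assumption: the (2S,5S) enantiomer of trans-2,5-diphenylpyrrolidine is taken as the one that delivers chlorine to the enamine face giving the 18R aldehyde 11; if the sense is the reverse, its enantiomer is used and nothing else changes.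
- The CIP descriptors of C12, C14 and C18 change along the route only because substituent priorities change; no centre is inverted after it is set.

**Route**

Step 1
Reactants: 1 methyl (S)-3-hydroxy-2-methylpropanoate
Product: 2 methyl (S)-3-[(tert-butyldimethylsilyl)oxy]-2-methylpropanoate
Conditions: TBSCl, imidazole, CH2Cl2, 0 °C → rt
Reagents that add atoms: tert-butyldimethylsilyl chloride, CC(C)(C)[Si](C)(C)Cl
Why: Imidazole-promoted O-silylation of the primary alcohol, which leaves the α-stereocentre (future C12) untouched.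

Step 2
Reactants: 2 methyl (S)-3-[(tert-butyldimethylsilyl)oxy]-2-methylpropanoate
Product: 3 (R)-3-[(tert-butyldimethylsilyl)oxy]-2-methylpropan-1-ol
Conditions: i-Bu2AlH, CH2Cl2, −78 → 0 °C
Reagents that add atoms: none
Why: Hydride reduction of the ester to the primary alcohol at low temperature, without enolisation of the α-centre.

Step 3
Reactants: 3 (R)-3-[(tert-butyldimethylsilyl)oxy]-2-methylpropan-1-ol
Product: 4 (S)-tert-butyl(3-iodo-2-methylpropoxy)dimethylsilane
Conditions: I2, PPh3, imidazole, CH2Cl2, 0 °C → rt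
Reagents that add atoms: iodine, II
Why: Appel-type iodination, an SN2 displacement of the oxyphosphonium at the primary carbon that does not involve the stereocentre.

Step 4
Reactants: 4 (S)-tert-butyl(3-iodo-2-methylpropoxy)dimethylsilane
Product: 5 (S)-[3-[(tert-butyldimethylsilyl)oxy]-2-methylpropyl]triphenylphosphonium iodide
Conditions: PPh3, MeCN, reflux
Reagents that add atoms: triphenylphosphine, c1ccc(cc1)P(c1ccccc1)c1ccccc1
Why: SN2 quaternisation of triphenylphosphine by the primary iodide gives the Wittig salt.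

Step 5
Reactants: 6 tert-butyl 2-[(4R,6S)-6-(hydroxymethyl)-2,2-dimethyl-1,3-dioxan-4-yl]acetate
Product: 7 tert-butyl 2-[(4R,6S)-6-formyl-2,2-dimethyl-1,3-dioxan-4-yl]acetate
Conditions: Dess–Martin periodinane, pyridine, CH2Cl2, 0 °C → rt
Reagents that add atoms: none
Why: Dess–Martin oxidation of the primary alcohol to the α-alkoxy aldehyde (C14) under buffered conditions that neither epimerise C15 nor open the acetonide.

Step 6
Reactants: 5 (S)-[3-[(tert-butyldimethylsilyl)oxy]-2-methylpropyl]triphenylphosphonium iodide; 7 tert-butyl 2-[(4R,6S)-6-formyl-2,2-dimethyl-1,3-dioxan-4-yl]acetate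
Product: 9 tert-butyl 2-[(4R,6S)-6-[(1Z,3R)-4-[(tert-butyldimethylsilyl)oxy]-3-methylbut-1-en-1-yl]-2,2-dimethyl-1,3-dioxan-4-yl]acetate, via phosphorus ylide 8 (not isolated)
Conditions: NaN(SiMe3)2, THF, 0 °C; then 7, −78 °C → rt
Reagents that add atoms: none
Why: Wittig olefination with a non-stabilised ylide: under salt-poor conditions at −78 °C the kinetic cis-oxaphosphetane collapses to the (Z)-C13=C14 alkene, and the fast addition leaves C15 and C12 untouched.

Step 7
Reactants: 9 tert-butyl 2-[(4R,6S)-6-[(1Z,3R)-4-[(tert-butyldimethylsilyl)oxy]-3-methylbut-1-en-1-yl]-2,2-dimethyl-1,3-dioxan-4-yl]acetate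
Product: 10 2-[(4R,6S)-6-[(1Z,3R)-4-[(tert-butyldimethylsilyl)oxy]-3-methylbut-1-en-1-yl]-2,2-dimethyl-1,3-dioxan-4-yl]acetaldehyde
Conditions: i-Bu2AlH (1.1 equiv), toluene, −78 °C
Reagents that add atoms: none
Why: Partial hydride reduction: the tetrahedral aluminium hemiacetal of the hindered tert-butyl ester is stable at −78 °C and releases the C19 aldehyde only on work-up, with the silyl ether, acetonide and alkene inert.

Step 8
Reactants: 10 2-[(4R,6S)-6-[(1Z,3R)-4-[(tert-butyldimethylsilyl)oxy]-3-methylbut-1-en-1-yl]-2,2-dimethyl-1,3-dioxan-4-yl]acetaldehyde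
Product: 11 (2R)-2-chloro-2-[(4R,6S)-6-[(1Z,3R)-4-[(tert-butyldimethylsilyl)oxy]-3-methylbut-1-en-1-yl]-2,2-dimethyl-1,3-dioxan-4-yl]acetaldehyde
Conditions: (2S,5S)-2,5-diphenylpyrrolidine (10 mol %), NCS, CH2Cl2, 0 °C → rt
Reagents that add atoms: N-chlorosuccinimide, O=C1CCC(=O)N1Cl
Why: Enamine-catalysed asymmetric α-chlorination of an aldehyde: the C2-symmetric pyrrolidine forms the (E)-enamine and its flanking phenyl group blocks one face, so NCS chlorinates C18 on the other face to set 18R (chlorine anti to the C17 oxygen), and the product is used at once to avoid epimerisation.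

Step 9
Reactants: 11 (2R)-2-chloro-2-[(4R,6S)-6-[(1Z,3R)-4-[(tert-butyldimethylsilyl)oxy]-3-methylbut-1-en-1-yl]-2,2-dimethyl-1,3-dioxan-4-yl]acetaldehyde; 12 1-butyne
Product: 14 C11–C23 chlorohydrin (11-OTBS; 12R-CH3; 13Z-ene; 15S,17R-O-isopropylidene; 18S-Cl; 19S-OH; 20-yne), via lithium butynide 13 (not isolated)
Conditions: n-BuLi, THF, −78 °C; then 11, −78 °C; AcOH quench at −78 °C
Reagents that add atoms: none
Why: Acetylide addition to an α-chloro aldehyde through the Cornforth-type (dipole-minimised) transition state, in which C–Cl lies anti to C=O and the nucleophile passes the α-hydrogen, gives the 18,19-anti chlorohydrin and so sets 19S, while the cold acidic quench prevents closure of the lithium alkoxide onto C18.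

Step 10
Reactants: 14 C11–C23 chlorohydrin
Product: 15 C11–C23 key-step precursor (11-OTBS; 12R-CH3; 13Z-ene; 15S,17R-O-isopropylidene; 18R-Cl; 19S-OTBS; 20-yne)
Conditions: TBSOTf, 2,6-lutidine, CH2Cl2, −78 → 0 °C
Reagents that add atoms: tert-butyldimethylsilyl trifluoromethanesulfonate, CC(C)(C)[Si](C)(C)OS(=O)(=O)C(F)(F)F
Why: Silylation of the hindered propargylic alcohol with the silyl triflate and a non-nucleophilic base, conditions that cannot trigger epoxide formation from the chlorohydrin.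

Step 11
Reactants: 15 C11–C23 key-step precursor
Product: 17 C11–C23 13,14-diol (11-OTBS; 12S-CH3; 13R,14R-diol; 15S,17R-O-isopropylidene; 18R-Cl; 19S-OTBS; 20-yne), via dioxoosmium glycolate 16 (not isolated)
Conditions: OsO4 (5 mol %), NMO, acetone/H2O, rt
Reagents that add atoms: osmium tetroxide, O=[Os](=O)(=O)=O; N-methylmorpholine N-oxide, C[N+]1([O-])CCOCC1; water, O
Why: OsO4 adds suprafacially to C13=C14 by [3+2] cycloaddition to the glycolate 16 of hexavalent osmium, which NMO reoxidises and water hydrolyses, so both C–O bonds form on one face and the Z geometry becomes the 13,14-erythro diol; the closest known reaction type is the catalytic OsO4/NMO syn dihydroxylation of Z-configured allylic ethers, which goes anti to the allylic oxygen. No ring of the target is closed; the only ring formed is the transient five-membered osmate ester, opened again on hydrolysis. C14 is controlled by C15: 1,3-allylic strain in the Z alkene holds C15–H in the alkene plane, the dioxane oxygen O15 with its gem-dimethyl carbon covers one face, and osmium enters from the C16 side, which gives the C14/C15 erythro relationship. C13 is set by the same face choice, which C12 reinforces: with C12–H eclipsing the alkene, the CH2OTBS arm lies on the face that carries O15 and only the methyl group on the open face. The step needs diastereofacial selectivity only (syn addition and the site are intrinsic), and it is secured by the two H-eclipsed allylic stereocentres acting in the same sense. The alkyne, the secondary chloride, both silyl ethers and the acetonide are inert to OsO4/NMO at room temperature.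

Step 12
Reactants: 17 C11–C23 13,14-diol
Product: 18 C11–C23 bis-acetonide (11-OTBS; 12S-CH3; 13R,14S-O-isopropylidene; 15S,17R-O-isopropylidene; 18R-Cl; 19S-OTBS; 20-yne)
Conditions: Me2C(OMe)2, PPTS (cat.), CH2Cl2, rt
Reagents that add atoms: 2,2-dimethoxypropane, COC(C)(C)OC
Why: Acid-catalysed transketalisation: the erythro 13,14-diol closes a cis-dioxolane, the only pairing left open by the 15,17-acetonide, and PPTS is too weak to cleave the silyl ethers.

Step 13
Reactants: 18 C11–C23 bis-acetonide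
Product: 19 (20Z)-21-(triethoxysilyl)-20-ene derived from 18 (other groups as in 18)
Conditions: [Cp*Ru(MeCN)3]PF6 (5 mol %), (EtO)3SiH, CH2Cl2, 0 °C → rt
Reagents that add atoms: triethoxysilane, CCO[SiH](OCC)OCC
Why: Ruthenium-catalysed trans-hydrosilylation of an internal alkyne: H and Si add anti across C20≡C21 so that C19 and C22 end up trans, and the position of silicon (expected at C21, away from the branched C19) is immaterial because silicon is removed in step 14.

Step 14
Reactants: 19 (20Z)-21-(triethoxysilyl)-20-ene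
Product: 20 C11–C23 (20E)-alkene (11-OTBS; 12S; 13R,14S- and 15S,17R-acetonides; 18R-Cl; 19S-OTBS)
Conditions: AgF, THF/MeOH/H2O, rt, dark
Reagents that add atoms: none
Why: Protodesilylation of an alkenylsilane: fluoride activates the trialkoxysilyl group, the alkenyl group passes to silver and is protonated with retention, which gives the (E)-C20=C21 alkene while the far less fluorophilic TBS ethers should remain.

Step 15
Reactants: 20 C11–C23 (20E)-alkene
Product: 21 C11 alcohol (as 20 with 11-OH)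
Conditions: HF·pyridine, pyridine, THF, 0 °C
Reagents that add atoms: none
Why: Selective desilylation: buffered HF·pyridine cleaves the unhindered primary TBS ether much faster than the secondary C19 ether flanked by CHCl and leaves both acetonides intact.

Step 16
Reactants: 21 C11 alcohol
Product: 22 C11 aldehyde (12R; otherwise as 20)
Conditions: Dess–Martin periodinane, pyridine, CH2Cl2, 0 °C → rt
Reagents that add atoms: none
Why: Dess–Martin oxidation under pyridine buffer gives the α-methyl-β-alkoxy aldehyde without epimerisation at C12 or β-elimination; it is used directly.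

Step 17
Reactants: 22 C11 aldehyde
Product: 23 C10–C23 terminal alkyne (C10≡C11; 12S; otherwise as 20)
Conditions: dimethyl (1-diazo-2-oxopropyl)phosphonate, K2CO3, MeOH, 0 °C → rt
Reagents that add atoms: dimethyl (1-diazo-2-oxopropyl)phosphonate, COP(=O)(OC)C(=[N+]=[N-])C(C)=O
Why: Ohira–Bestmann (Seyferth–Gilbert) homologation: methanolysis of the reagent gives the diazomethylphosphonate anion, which adds to the aldehyde, and loss of phosphate and N2 with 1,2-hydride shift delivers the C10≡C11 alkyne under carbonate conditions mild enough to preserve C12.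

Step 18
Reactants: 23 C10–C23 terminal alkyne
Product: 25 C9–C23 methyl ynoate (12S; otherwise as 20), via lithium acetylide 24 (not isolated)
Conditions: n-BuLi, THF, −78 °C; ClCO2Me, −78 → −20 °C
Reagents that add atoms: methyl chloroformate, COC(=O)Cl
Why: Deprotonation of the terminal alkyne and C-acylation of the lithium acetylide with methyl chloroformate installs C9; at −78 °C n-BuLi attacks neither the secondary chloride nor the silyl ether.

Step 19
Reactants: 25 C9–C23 methyl ynoate
Product: 26 methyl (10Z)-11-chloro-10-enoate C9–C23 (12R; otherwise as 20)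
Conditions: LiCl, AcOH, MeCN, 80 °C
Reagents that add atoms: lithium chloride, [Li+].[Cl-]
Why: Hydrohalogenation of a 2-ynoate: chloride adds in conjugate fashion to C11 and the allenolate is protonated anti to it, which gives the (Z)-3-chloro-2-enoate with chlorine cis to C9, the 10Z geometry of the target.

Step 20
Reactants: 26 methyl (10Z)-11-chloro-10-enoate
Product: 27 (10Z)-11-chloro allylic alcohol (C9–OH)
Conditions: i-Bu2AlH, CH2Cl2, −78 °C
Reagents that add atoms: none
Why: 1,2-Reduction of the enoate to the allylic alcohol by i-Bu2AlH at low temperature, which touches neither the alkenyl nor the alkyl chloride.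

Step 21
Reactants: 27 (10Z)-11-chloro allylic alcohol
Product: 28 (10Z)-11-chloro enal (C9 aldehyde)
Conditions: MnO2, CH2Cl2, rt
Reagents that add atoms: none
Why: MnO2 oxidises the allylic alcohol selectively under neutral conditions, so the Z-chloroenal should form without isomerisation.

Step 22
Reactants: 29 (S)-cyclohex-3-ene-1-carboxylic acid
Product: 30 (1S,4S,5S)-4-iodo-6-oxabicyclo[3.2.1]octan-7-one
Conditions: I2, KI, NaHCO3, H2O/CH2Cl2, rt, dark
Reagents that add atoms: iodine, II
Why: Iodolactonisation: the carboxylate opens the iodonium ion anti and can only reach C3′ on its own ring face, so O3′ becomes cis to the carboxyl carbon and iodine at C4′ trans to O3′.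

Step 23
Reactants: 30 (1S,4S,5S)-4-iodo-6-oxabicyclo[3.2.1]octan-7-one
Product: 32 allyl (1S,3S,6R)-7-oxabicyclo[4.1.0]heptane-3-carboxylate, via iodohydrin allyl ester 31 (not isolated)
Conditions: K2CO3, allyl alcohol, rt
Reagents that add atoms: allyl alcohol, C=CCO
Why: Base-mediated transesterification opens the strained lactone to the allyl ester, and the liberated C3′ alkoxide displaces the antiperiplanar iodide (intramolecular Williamson closure) to give the epoxide cis to the ester.

Step 24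
Reactants: 32 allyl (1S,3S,6R)-7-oxabicyclo[4.1.0]heptane-3-carboxylate
Product: 33 allyl (1S,3R,4R)-3-acetoxy-4-hydroxycyclohexane-1-carboxylate
Conditions: AcOH, NaOAc, 80 °C
Reagents that add atoms: acetic acid, CC(=O)O
Why: Trans-diaxial (Fürst–Plattner) acetolysis of the epoxide: acetate enters with inversion from the face opposite the epoxide oxygen, that is trans to the ester, and either regioisomer leads to the same acetoxonium ion in step 25.

Step 25
Reactants: 33 allyl (1S,3R,4R)-3-acetoxy-4-hydroxycyclohexane-1-carboxylate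
Product: 37 allyl (1S,3R,4S)-3,4-dihydroxycyclohexane-1-carboxylate, via triflate 34 (not isolated), via acetoxonium triflate 35 (not isolated), via cis monoacetate 36 (not isolated)
Conditions: Tf2O, pyridine, CH2Cl2, −20 °C → rt; H2O; then K2CO3, allyl alcohol, rt
Reagents that add atoms: none
Why: Neighbouring-group participation: the antiperiplanar acetate displaces the axial triflate with inversion to a cis-fused acetoxonium ion, whose hydrolysis and deacetylation (allyl alcohol keeps the allyl ester) give the cis-diol with both oxygens trans to the ester, so the two inversions from the epoxide set 3′R and 4′S.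

Step 26
Reactants: 37 allyl (1S,3R,4S)-3,4-dihydroxycyclohexane-1-carboxylate
Product: 38 allyl (1S,3R,4S)-4-[(tert-butyldimethylsilyl)oxy]-3-hydroxycyclohexane-1-carboxylate
Conditions: TBSCl, imidazole, DMF, 0 °C
Reagents that add atoms: tert-butyldimethylsilyl chloride, CC(C)(C)[Si](C)(C)Cl
Why: Regioselective silylation: with the ester equatorial the C4′ hydroxyl is equatorial and the C3′ hydroxyl axial, so TBSCl at 0 °C should take the more accessible C4′–OH.

Step 27
Reactants: 39 (tert-butyldimethylsilyloxy)acetaldehyde; 40 2-(triphenylphosphoranylidene)propanal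
Product: 41 (E)-4-[(tert-butyldimethylsilyl)oxy]-2-methylbut-2-enal
Conditions: toluene, 80 °C
Reagents that add atoms: none
Why: Wittig olefination with a stabilised formyl ylide gives the (E)-trisubstituted enal (the future C6=C7 bond) under thermodynamic control.

Step 28
Reactants: 41 (E)-4-[(tert-butyldimethylsilyl)oxy]-2-methylbut-2-enal; 42 triethyl (E)-4-phosphonocrotonate
Product: 44 ethyl (2E,4E,6E)-8-[(tert-butyldimethylsilyl)oxy]-6-methylocta-2,4,6-trienoate, via lithiated phosphonocrotonate 43 (not isolated)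
Conditions: LiN(SiMe3)2, THF, −78 °C; then 41, −78 → 0 °C
Reagents that add atoms: none
Why: Vinylogous Horner–Wadsworth–Emmons reaction: the lithiated phosphonocrotonate attacks through its α-carbon and syn-elimination of phosphate gives the new (E)-C4=C5 bond.

Step 29
Reactants: 44 ethyl (2E,4E,6E)-8-[(tert-butyldimethylsilyl)oxy]-6-methylocta-2,4,6-trienoate
Product: 45 ethyl (2E,4E,6E)-8-hydroxy-6-methylocta-2,4,6-trienoate
Conditions: HF·pyridine, THF, 0 °C → rt
Reagents that add atoms: none
Why: Fluoride cleavage of the primary allylic silyl ether, to which the ester and the triene are inert.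

Step 30
Reactants: 45 ethyl (2E,4E,6E)-8-hydroxy-6-methylocta-2,4,6-trienoate
Product: 46 ethyl (2E,4E,6E)-8-bromo-6-methylocta-2,4,6-trienoate
Conditions: CBr4, PPh3, CH2Cl2, 0 °C
Reagents that add atoms: carbon tetrabromide, BrC(Br)(Br)Br
Why: Appel bromination: SN2 displacement of the oxyphosphonium at the primary allylic carbon, without allylic transposition at 0 °C.

Step 31
Reactants: 46 ethyl (2E,4E,6E)-8-bromo-6-methylocta-2,4,6-trienoate
Product: 47 ethyl (2E,4E,6E)-8-(diethoxyphosphoryl)-6-methylocta-2,4,6-trienoate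
Conditions: P(OEt)3, toluene, 100 °C
Reagents that add atoms: triethyl phosphite, CCOP(OCC)OCC
Why: Michaelis–Arbuzov reaction at the primary allylic bromide, which keeps the conjugated (E,E,E)-triene.

Step 32
Reactants: 47 ethyl (2E,4E,6E)-8-(diethoxyphosphoryl)-6-methylocta-2,4,6-trienoate
Product: 48 (2E,4E,6E)-8-(diethoxyphosphoryl)-6-methylocta-2,4,6-trienoic acid
Conditions: LiOH, THF/H2O, rt; then aq. HCl to pH 3
Reagents that add atoms: lithium hydroxide, [Li+].[OH-]
Why: Saponification of the ethyl ester; the diethyl phosphonate is not hydrolysed by LiOH at room temperature.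

Step 33
Reactants: 48 (2E,4E,6E)-8-(diethoxyphosphoryl)-6-methylocta-2,4,6-trienoic acid; 38 allyl (1S,3R,4S)-4-[(tert-butyldimethylsilyl)oxy]-3-hydroxycyclohexane-1-carboxylate
Product: 50 allyl (1S,3R,4S)-4-[(tert-butyldimethylsilyl)oxy]-3-[[(2E,4E,6E)-8-(diethoxyphosphoryl)-6-methylocta-2,4,6-trienoyl]oxy]cyclohexane-1-carboxylate, via mixed anhydride 49 (not isolated)
Conditions: 2,4,6-Cl3C6H2COCl, Et3N, THF, rt; then 38, DMAP, toluene, rt
Reagents that add atoms: none
Why: Yamaguchi esterification: the mixed anhydride acylates DMAP and the acylpyridinium is captured by the hindered axial C3′ hydroxyl with retention at C3′.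

Step 34
Reactants: 50 allyl (1S,3R,4S)-4-[(tert-butyldimethylsilyl)oxy]-3-[[(2E,4E,6E)-8-(diethoxyphosphoryl)-6-methylocta-2,4,6-trienoyl]oxy]cyclohexane-1-carboxylate; 28 (10Z)-11-chloro enal
Product: 52 fully protected pentaene allyl ester (C1–C23 chain on O3′; 19-OTBS; 4′-OTBS; 13,14- and 15,17-acetonides), via lithiated phosphonate 51 (not isolated)
Conditions: LiN(SiMe3)2, THF, −78 °C; then 28, −78 → 0 °C
Reagents that add atoms: none
Why: Horner–Wadsworth–Emmons olefination of the trienyl phosphonate anion (deprotonated selectively at C8) with the enal gives the (E)-C8=C9 bond and completes the pentaene, the low temperature disfavouring addition–elimination at the chlorine-bearing C11.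

Step 35
Reactants: 52 fully protected pentaene allyl ester
Product: 53 protected pentaene carboxylic acid (free C1′ carboxyl; otherwise as 52)
Conditions: Pd(PPh3)4 (5 mol %), dimedone, THF, rt
Reagents that add atoms: none
Why: Deallylation by zerovalent palladium (Tsuji–Trost type): the π-allyl complex formed from the allyl ester is intercepted by dimedone, a neutral soft nucleophile that cannot add to the pentaenoate.

Step 36
Reactants: 53 protected pentaene carboxylic acid
Product: 54 (1S,3R,4S)-3-[[(2E,4E,6E,8E,10Z,12R,13R,14S,15S,17R,18R,19S,20E)-11,18-dichloro-13,14,15,17,19-pentahydroxy-6,12-dimethyltricosa-2,4,6,8,10,20-hexaenoyl]oxy]-4-hydroxycyclohexane-1-carboxylic acid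
Conditions: 48 % aq. HF, MeCN, 0 °C → rt
Reagents that add atoms: none
Why: Acid-mediated global deprotection: aqueous HF cleaves both TBS ethers and hydrolyses both acetonides, and the acidic medium avoids base-induced epoxide closure of the C17–C19 chlorohydrin and acyl migration between O3′ and O4′.

**Compound list**

1 | methyl (S)-3-hydroxy-2-methylpropanoate (Roche ester) | COC(=O)[C@@H](C)CO | starting material
2 | methyl (S)-3-[(tert-butyldimethylsilyl)oxy]-2-methylpropanoate | COC(=O)[C@@H](C)CO[Si](C)(C)C(C)(C)C | intermediate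
3 | (R)-3-[(tert-butyldimethylsilyl)oxy]-2-methylpropan-1-ol | OC[C@@H](C)CO[Si](C)(C)C(C)(C)C | intermediate
4 | (S)-tert-butyl(3-iodo-2-methylpropoxy)dimethylsilane | IC[C@@H](C)CO[Si](C)(C)C(C)(C)C | intermediate
5 | (S)-[3-[(tert-butyldimethylsilyl)oxy]-2-methylpropyl]triphenylphosphonium iodide | [I-].c1ccccc1[P+](c1ccccc1)(c1ccccc1)C[C@@H](C)CO[Si](C)(C)C(C)(C)C | intermediate
6 | tert-butyl 2-[(4R,6S)-6-(hydroxymethyl)-2,2-dimethyl-1,3-dioxan-4-yl]acetate | CC(C)(C)OC(=O)C[C@H]1C[C@H](OC(C)(C)O1)CO | starting material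
7 | tert-butyl 2-[(4R,6S)-6-formyl-2,2-dimethyl-1,3-dioxan-4-yl]acetate | CC(C)(C)OC(=O)C[C@H]1C[C@H](OC(C)(C)O1)C=O | intermediate
8 | (S)-[3-[(tert-butyldimethylsilyl)oxy]-2-methylpropylidene]triphenylphosphorane (formed in the flask) | c1ccccc1P(c1ccccc1)(c1ccccc1)=C[C@@H](C)CO[Si](C)(C)C(C)(C)C | intermediate
9 | tert-butyl 2-[(4R,6S)-6-[(1Z,3R)-4-[(tert-butyldimethylsilyl)oxy]-3-methylbut-1-en-1-yl]-2,2-dimethyl-1,3-dioxan-4-yl]acetate (C11–C19; 12R,15S,17R) | CC(C)(C)OC(=O)C[C@H]1C[C@H](OC(C)(C)O1)/C=C\[C@@H](C)CO[Si](C)(C)C(C)(C)C | intermediate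
10 | 2-[(4R,6S)-6-[(1Z,3R)-4-[(tert-butyldimethylsilyl)oxy]-3-methylbut-1-en-1-yl]-2,2-dimethyl-1,3-dioxan-4-yl]acetaldehyde | O=CC[C@H]1C[C@H](OC(C)(C)O1)/C=C\[C@@H](C)CO[Si](C)(C)C(C)(C)C | intermediate
11 | (2R)-2-chloro-2-[(4R,6S)-6-[(1Z,3R)-4-[(tert-butyldimethylsilyl)oxy]-3-methylbut-1-en-1-yl]-2,2-dimethyl-1,3-dioxan-4-yl]acetaldehyde (18R) | O=C[C@H](Cl)[C@H]1C[C@H](OC(C)(C)O1)/C=C\[C@@H](C)CO[Si](C)(C)C(C)(C)C | intermediate
12 | 1-butyne | CCC#C | starting material
13 | lithium but-1-yn-1-ide (formed in the flask) | CCC#C[Li] | intermediate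
14 | C11–C23 chlorohydrin: 11-OTBS; 12R-CH3; 13Z-ene; 15S,17R-O-isopropylidene; 18S-Cl; 19S-OH; 20-yne | CCC#C[C@H](O)[C@H](Cl)[C@H]1C[C@H](OC(C)(C)O1)/C=C\[C@@H](C)CO[Si](C)(C)C(C)(C)C | intermediate
15 | C11–C23 key-step precursor: 11-OTBS; 12R-CH3; 13Z-ene; 15S,17R-O-isopropylidene; 18R-Cl; 19S-OTBS; 20-yne | CCC#C[C@H](O[Si](C)(C)C(C)(C)C)[C@H](Cl)[C@H]1C[C@H](OC(C)(C)O1)/C=C\[C@@H](C)CO[Si](C)(C)C(C)(C)C | intermediate
16 | 13,14-cyclic dioxoosmium glycolate of 15 (hexavalent osmium; formed in the flask) | CCC#C[C@H](O[Si](C)(C)C(C)(C)C)[C@H](Cl)[C@H]1C[C@H](OC(C)(C)O1)[C@@H]2O[Os](=O)(=O)O[C@@H]2[C@@H](C)CO[Si](C)(C)C(C)(C)C | intermediate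
17 | C11–C23 13,14-diol: 11-OTBS; 12S-CH3; 13R,14R-diol; 15S,17R-O-isopropylidene; 18R-Cl; 19S-OTBS; 20-yne | CCC#C[C@H](O[Si](C)(C)C(C)(C)C)[C@H](Cl)[C@H]1C[C@H](OC(C)(C)O1)[C@H](O)[C@H](O)[C@@H](C)CO[Si](C)(C)C(C)(C)C | intermediate
18 | C11–C23 bis-acetonide: 11-OTBS; 12S-CH3; 13R,14S-O-isopropylidene; 15S,17R-O-isopropylidene; 18R-Cl; 19S-OTBS; 20-yne | CCC#C[C@H](O[Si](C)(C)C(C)(C)C)[C@H](Cl)[C@H]1C[C@H](OC(C)(C)O1)[C@@H]2OC(C)(C)O[C@@H]2[C@@H](C)CO[Si](C)(C)C(C)(C)C | intermediate
19 | (20Z)-21-(triethoxysilyl)-20-ene derived from 18 (C19 and Si cis; a C20-silyl regioisomer would converge in step 14) | CC/C([Si](OCC)(OCC)OCC)=C/[C@H](O[Si](C)(C)C(C)(C)C)[C@H](Cl)[C@H]1C[C@H](OC(C)(C)O1)[C@@H]2OC(C)(C)O[C@@H]2[C@@H](C)CO[Si](C)(C)C(C)(C)C | intermediate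
20 | C11–C23 (20E)-alkene: 11-OTBS; 12S; 13R,14S- and 15S,17R-acetonides; 18R-Cl; 19S-OTBS | CC/C=C/[C@H](O[Si](C)(C)C(C)(C)C)[C@H](Cl)[C@H]1C[C@H](OC(C)(C)O1)[C@@H]2OC(C)(C)O[C@@H]2[C@@H](C)CO[Si](C)(C)C(C)(C)C | intermediate
21 | C11 alcohol (as 20 with 11-OH) | CC/C=C/[C@H](O[Si](C)(C)C(C)(C)C)[C@H](Cl)[C@H]1C[C@H](OC(C)(C)O1)[C@@H]2OC(C)(C)O[C@@H]2[C@@H](C)CO | intermediate
22 | C11 aldehyde (12R; otherwise as 20) | CC/C=C/[C@H](O[Si](C)(C)C(C)(C)C)[C@H](Cl)[C@H]1C[C@H](OC(C)(C)O1)[C@@H]2OC(C)(C)O[C@@H]2[C@@H](C)C=O | intermediate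
23 | C10–C23 terminal alkyne (12S; otherwise as 20) | CC/C=C/[C@H](O[Si](C)(C)C(C)(C)C)[C@H](Cl)[C@H]1C[C@H](OC(C)(C)O1)[C@@H]2OC(C)(C)O[C@@H]2[C@@H](C)C#C | intermediate
24 | lithium acetylide of 23 (formed in the flask) | CC/C=C/[C@H](O[Si](C)(C)C(C)(C)C)[C@H](Cl)[C@H]1C[C@H](OC(C)(C)O1)[C@@H]2OC(C)(C)O[C@@H]2[C@@H](C)C#C[Li] | intermediate
25 | C9–C23 methyl ynoate (12S; otherwise as 20) | CC/C=C/[C@H](O[Si](C)(C)C(C)(C)C)[C@H](Cl)[C@H]1C[C@H](OC(C)(C)O1)[C@@H]2OC(C)(C)O[C@@H]2[C@@H](C)C#CC(=O)OC | intermediate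
26 | methyl (10Z)-11-chloro-10-enoate C9–C23 (12R; otherwise as 20) | CC/C=C/[C@H](O[Si](C)(C)C(C)(C)C)[C@H](Cl)[C@H]1C[C@H](OC(C)(C)O1)[C@@H]2OC(C)(C)O[C@@H]2[C@@H](C)/C(Cl)=C/C(=O)OC | intermediate
27 | (10Z)-11-chloro allylic alcohol (C9–OH; otherwise as 26) | CC/C=C/[C@H](O[Si](C)(C)C(C)(C)C)[C@H](Cl)[C@H]1C[C@H](OC(C)(C)O1)[C@@H]2OC(C)(C)O[C@@H]2[C@@H](C)/C(Cl)=C/CO | intermediate
28 | (10Z)-11-chloro enal (C9 aldehyde; otherwise as 26) | CC/C=C/[C@H](O[Si](C)(C)C(C)(C)C)[C@H](Cl)[C@H]1C[C@H](OC(C)(C)O1)[C@@H]2OC(C)(C)O[C@@H]2[C@@H](C)/C(Cl)=C/C=O | intermediate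
29 | (S)-cyclohex-3-ene-1-carboxylic acid | OC(=O)[C@@H]1CC=CCC1 | starting material
30 | (1S,4S,5S)-4-iodo-6-oxabicyclo[3.2.1]octan-7-one | O=C1O[C@H]2C[C@@H]1CC[C@@H]2I | intermediate
31 | allyl (1S,3S,4S)-3-hydroxy-4-iodocyclohexane-1-carboxylate (formed in the flask) | C=CCOC(=O)[C@@H]1C[C@H](O)[C@@H](I)CC1 | intermediate
32 | allyl (1S,3S,6R)-7-oxabicyclo[4.1.0]heptane-3-carboxylate | C=CCOC(=O)[C@@H]1C[C@@H]2O[C@@H]2CC1 | intermediate
33 | allyl (1S,3R,4R)-3-acetoxy-4-hydroxycyclohexane-1-carboxylate | C=CCOC(=O)[C@@H]1C[C@@H](OC(C)=O)[C@H](O)CC1 | intermediate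
34 | allyl (1S,3R,4R)-3-acetoxy-4-[(trifluoromethylsulfonyl)oxy]cyclohexane-1-carboxylate (formed in the flask) | C=CCOC(=O)[C@@H]1C[C@@H](OC(C)=O)[C@H](OS(=O)(=O)C(F)(F)F)CC1 | intermediate
35 | cis-fused 2-methyl-1,3-dioxolan-2-ylium (acetoxonium) triflate on C3′/C4′, both oxygens trans to the ester (formed in the flask) | C=CCOC(=O)[C@@H]1C[C@H]2OC(C)=[O+][C@H]2CC1.[O-]S(=O)(=O)C(F)(F)F | intermediate
36 | allyl (1S,3R,4S)-3-acetoxy-4-hydroxycyclohexane-1-carboxylate (formed in the flask) | C=CCOC(=O)[C@@H]1C[C@@H](OC(C)=O)[C@@H](O)CC1 | intermediate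
37 | allyl (1S,3R,4S)-3,4-dihydroxycyclohexane-1-carboxylate | C=CCOC(=O)[C@@H]1C[C@@H](O)[C@@H](O)CC1 | intermediate
38 | allyl (1S,3R,4S)-4-[(tert-butyldimethylsilyl)oxy]-3-hydroxycyclohexane-1-carboxylate | C=CCOC(=O)[C@@H]1C[C@@H](O)[C@@H](O[Si](C)(C)C(C)(C)C)CC1 | intermediate
39 | (tert-butyldimethylsilyloxy)acetaldehyde | O=CCO[Si](C)(C)C(C)(C)C | starting material
40 | 2-(triphenylphosphoranylidene)propanal | CC(C=O)=P(c1ccccc1)(c1ccccc1)c1ccccc1 | starting material
41 | (E)-4-[(tert-butyldimethylsilyl)oxy]-2-methylbut-2-enal | O=C/C(C)=C/CO[Si](C)(C)C(C)(C)C | intermediate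
42 | triethyl (E)-4-phosphonocrotonate | CCOC(=O)/C=C/CP(=O)(OCC)OCC | starting material
43 | lithiated triethyl 4-phosphonocrotonate (formed in the flask) | [Li+].CCOC(=O)/C=C/[CH-]P(=O)(OCC)OCC | intermediate
44 | ethyl (2E,4E,6E)-8-[(tert-butyldimethylsilyl)oxy]-6-methylocta-2,4,6-trienoate | CCOC(=O)/C=C/C=C/C(C)=C/CO[Si](C)(C)C(C)(C)C | intermediate
45 | ethyl (2E,4E,6E)-8-hydroxy-6-methylocta-2,4,6-trienoate | CCOC(=O)/C=C/C=C/C(C)=C/CO | intermediate
46 | ethyl (2E,4E,6E)-8-bromo-6-methylocta-2,4,6-trienoate | CCOC(=O)/C=C/C=C/C(C)=C/CBr | intermediate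
47 | ethyl (2E,4E,6E)-8-(diethoxyphosphoryl)-6-methylocta-2,4,6-trienoate | CCOC(=O)/C=C/C=C/C(C)=C/CP(=O)(OCC)OCC | intermediate
48 | (2E,4E,6E)-8-(diethoxyphosphoryl)-6-methylocta-2,4,6-trienoic acid | OC(=O)/C=C/C=C/C(C)=C/CP(=O)(OCC)OCC | intermediate
49 | mixed anhydride of 48 with 2,4,6-trichlorobenzoic acid (formed in the flask) | O=C(OC(=O)/C=C/C=C/C(C)=C/CP(=O)(OCC)OCC)c1c(Cl)cc(Cl)cc1Cl | intermediate
50 | allyl (1S,3R,4S)-4-[(tert-butyldimethylsilyl)oxy]-3-[[(2E,4E,6E)-8-(diethoxyphosphoryl)-6-methylocta-2,4,6-trienoyl]oxy]cyclohexane-1-carboxylate | C=CCOC(=O)[C@@H]1C[C@@H](OC(=O)/C=C/C=C/C(C)=C/CP(=O)(OCC)OCC)[C@@H](O[Si](C)(C)C(C)(C)C)CC1 | intermediate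
51 | C8-lithiated 50 (formed in the flask) | [Li+].C=CCOC(=O)[C@@H]1C[C@@H](OC(=O)/C=C/C=C/C(C)=C/[CH-]P(=O)(OCC)OCC)[C@@H](O[Si](C)(C)C(C)(C)C)CC1 | intermediate
52 | fully protected pentaene allyl ester: (2E,4E,6E,8E,10Z,20E) C1–C23 acyl chain on O3′; 19-OTBS; 4′-OTBS; 13,14- and 15,17-acetonides; allyl ester at C1′ | CC/C=C/[C@H](O[Si](C)(C)C(C)(C)C)[C@H](Cl)[C@H]1C[C@H](OC(C)(C)O1)[C@@H]2OC(C)(C)O[C@@H]2[C@@H](C)/C(Cl)=C/C=C/C=C(C)/C=C/C=C/C(=O)O[C@@H]1C[C@@H](C(=O)OCC=C)CC[C@@H]1O[Si](C)(C)C(C)(C)C | intermediate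
53 | protected pentaene carboxylic acid (as 52 with free C1′ carboxyl) | CC/C=C/[C@H](O[Si](C)(C)C(C)(C)C)[C@H](Cl)[C@H]1C[C@H](OC(C)(C)O1)[C@@H]2OC(C)(C)O[C@@H]2[C@@H](C)/C(Cl)=C/C=C/C=C(C)/C=C/C=C/C(=O)O[C@@H]1C[C@@H](C(=O)O)CC[C@@H]1O[Si](C)(C)C(C)(C)C | intermediate
54 | (1S,3R,4S)-3-[[(2E,4E,6E,8E,10Z,12R,13R,14S,15S,17R,18R,19S,20E)-11,18-dichloro-13,14,15,17,19-pentahydroxy-6,12-dimethyltricosa-2,4,6,8,10,20-hexaenoyl]oxy]-4-hydroxycyclohexane-1-carboxylic acid | CC/C=C/[C@H](O)[C@H](Cl)[C@H](O)C[C@H](O)[C@H](O)[C@H](O)[C@@H](C)/C(Cl)=C/C=C/C=C(C)/C=C/C=C/C(=O)O[C@@H]1C[C@@H](C(=O)O)CC[C@@H]1O | target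

**Step count and risks**

Total step count: 36. Longest linear sequence: 23 steps (steps 1–4, 6–21 and 34–36, from the Roche ester 1).

Steps most likely to fail:

Step 8 (α-chlorination). The enamine of the β-alkoxy aldehyde may expel the C17 oxygen, or the catalyst may work against the bias of the C17 centre so that chlorine is delivered to both faces of C18. The fallback sets out from 10 and moves the control to a covalent auxiliary. Pinnick oxidation (NaClO2, NaH2PO4, 2-methyl-2-butene) gives the C11–C19 carboxylic acid F1. Pivaloyl chloride and Et3N convert it into the pivalic mixed anhydride F2, which acylates lithiated (R)-4-benzyl-2-oxazolidinone to give the N-acyl oxazolidinone F3. Its boron enolate (Bu2BOTf, i-Pr2NEt) is chlorinated by NCS on the face opposite the benzyl group to give the (18R)-α-chloro imide F4. LiBH4 removes the auxiliary and gives the (18S-descriptor, same geometry) 2-chloro alcohol F5, and Dess–Martin oxidation of it returns to the route at 11.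

Step 11 (key osmylation). Osmylation of the crowded Z alkene may be slow, and the C17–C23 chain folding over the alkene may lower the face selectivity set by C12 and C15. The fallback sets out from 9 and carries out the dihydroxylation before the C18–C23 portion exists. OsO4/NMO (or, for reagent control, stoichiometric OsO4 with a C2-symmetric chiral 1,2-diamine, which the absence of chloride and alkyne allows) converts 9 into the 13,14-diol tert-butyl ester F6. 2,2-Dimethoxypropane/PPTS gives the bis-acetonide ester F7, and i-Bu2AlH at −78 °C gives the bis-acetonide aldehyde F8. Chlorination as in step 8 gives the α-chloro aldehyde F9, and lithium butynide addition as in step 9 gives the bis-acetonide chlorohydrin F10. Silylation with TBSOTf/2,6-lutidine returns to the route at 18.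

Step 19 (hydrochlorination). Acetic acid at 80 °C may cleave or shift the acetonides and the allylic silyl ether, and reversible chloride addition may erode the Z geometry. The fallback sets out from 25 and builds the C11–Cl bond through tin under non-acidic conditions. Stannylcupration with Me3SnCu(SPh)Li (THF, −48 °C, then MeOH), run under equilibrating conditions, gives the methyl (10Z)-11-(trimethylstannyl)-10-enoate F11 with tin cis to the ester. Chlorodestannylation with CuCl2 in THF replaces tin by chlorine with retention and returns to the route at 26.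

**Further compounds**

F1 | step 8 | 2-[(4R,6S)-6-[(1Z,3R)-4-[(tert-butyldimethylsilyl)oxy]-3-methylbut-1-en-1-yl]-2,2-dimethyl-1,3-dioxan-4-yl]acetic acid | OC(=O)C[C@H]1C[C@H](OC(C)(C)O1)/C=C\[C@@H](C)CO[Si](C)(C)C(C)(C)C
F2 | step 8 | pivalic mixed anhydride of F1 | CC(C)(C)C(=O)OC(=O)C[C@H]1C[C@H](OC(C)(C)O1)/C=C\[C@@H](C)CO[Si](C)(C)C(C)(C)C
F3 | step 8 | (R)-4-benzyl-3-acyl-2-oxazolidinone of F1 | O=C1OC[C@@H](Cc2ccccc2)N1C(=O)C[C@H]1C[C@H](OC(C)(C)O1)/C=C\[C@@H](C)CO[Si](C)(C)C(C)(C)C
F4 | step 8 | (18R)-α-chloro imide of F3 | O=C1OC[C@@H](Cc2ccccc2)N1C(=O)[C@H](Cl)[C@H]1C[C@H](OC(C)(C)O1)/C=C\[C@@H](C)CO[Si](C)(C)C(C)(C)C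
F5 | step 8 | 2-chloro-2-[(4R,6S)-6-[(1Z,3R)-4-[(tert-butyldimethylsilyl)oxy]-3-methylbut-1-en-1-yl]-2,2-dimethyl-1,3-dioxan-4-yl]ethanol (C18 configured as in 11) | OC[C@H](Cl)[C@H]1C[C@H](OC(C)(C)O1)/C=C\[C@@H](C)CO[Si](C)(C)C(C)(C)C
F6 | step 11 | C11–C19 13,14-diol tert-butyl ester (11-OTBS; 15,17-acetonide; C13, C14 configured as in 17) | CC(C)(C)OC(=O)C[C@H]1C[C@H](OC(C)(C)O1)[C@H](O)[C@H](O)[C@@H](C)CO[Si](C)(C)C(C)(C)C
F7 | step 11 | C11–C19 bis-acetonide tert-butyl ester | CC(C)(C)OC(=O)C[C@H]1C[C@H](OC(C)(C)O1)[C@@H]2OC(C)(C)O[C@@H]2[C@@H](C)CO[Si](C)(C)C(C)(C)C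
F8 | step 11 | C11–C19 bis-acetonide aldehyde (C19 aldehyde) | O=CC[C@H]1C[C@H](OC(C)(C)O1)[C@@H]2OC(C)(C)O[C@@H]2[C@@H](C)CO[Si](C)(C)C(C)(C)C
F9 | step 11 | C11–C19 bis-acetonide (18R)-α-chloro aldehyde | O=C[C@H](Cl)[C@H]1C[C@H](OC(C)(C)O1)[C@@H]2OC(C)(C)O[C@@H]2[C@@H](C)CO[Si](C)(C)C(C)(C)C
F10 | step 11 | C11–C23 bis-acetonide chlorohydrin (19-OH; 20-yne; 18,19 configured as in 14) | CCC#C[C@H](O)[C@H](Cl)[C@H]1C[C@H](OC(C)(C)O1)[C@@H]2OC(C)(C)O[C@@H]2[C@@H](C)CO[Si](C)(C)C(C)(C)C
F11 | step 19 | methyl (10Z)-11-(trimethylstannyl)-10-enoate C9–C23 (otherwise as 25) | CC/C=C/[C@H](O[Si](C)(C)C(C)(C)C)[C@H](Cl)[C@H]1C[C@H](OC(C)(C)O1)[C@@H]2OC(C)(C)O[C@@H]2[C@@H](C)/C([Sn](C)(C)C)=C/C(=O)OC
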